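## Retrosynthetic overview

1. Target ⇐ desilylation and angeloylation of an α-methylene lactone, itself closed last by Pd-catalysed cyclocarbonylation of a 6-hydroxy-7-ethynyl cyclodecanone.
2. Ten-membered ring ⇐ Criegee-type 1,2-shift (C6 from C1 to O) of a decalyl silyl peroxide: the shared C1–C6 bond of the 6/6 bicycle is cut, giving the C1 ketone and C6–O with retention.
3. Decalin ⇐ Robinson annulation of ring A onto a ring B cyclohexanone, then C4 methylation, C3 reduction and hydroperoxysilylation of the C1=C2 alkene.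
4. Ring B ⇐ (R)-4-hydroxycyclohexenone (desymmetrising Kornblum–DeLaMare) by α′-methylation, α′-acetoxylation and OH-directed conjugate alkynylation.
5. Ring order: ring B (from cyclohexadiene) → ring A (annulation) → ten-membered carbocycle (ring expansion) → γ-lactone (carbonylation).

Assumption/convention: locants C1–C15 are those of the target's germacrane skeleton (C1 ketone, C3 carbinol, C4 and C10 methyl-bearing, C6 lactone O, C8 angelate, C11–C13 lactone carbons) and are used for every intermediate; 17 and 18 are drawn as open hydroxy ketones although they equilibrate with the transannular hemiketal.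

## Route

Step 1
Reactants: 1 cyclohexa-1,3-diene
Product: 3 (R)-4-hydroxycyclohex-2-en-1-one, via endoperoxide 2 (not isolated)
Conditions: O2, hν, tetraphenylporphyrin (0.1 mol%), CH2Cl2, −20 °C; then 6′-hydroxy-9-O-acetylquinine-type cinchona base (5 mol%, pseudo-enantiomer chosen for the R product), CH2Cl2, rt
Reagents that add atoms: oxygen, O=O
Why: Singlet-oxygen [4+2] cycloaddition gives the meso endoperoxide, and a catalytic enantioselective Kornblum–DeLaMare rearrangement (the chiral base removes one of the two enantiotopic bridgehead protons) sets C8 as R.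

Step 2
Reactants: 3 (R)-4-hydroxycyclohex-2-en-1-one
Product: 4 (4R)-4-hydroxy-6-methylcyclohex-2-en-1-one (both C6 epimers)
Conditions: LDA (2.2 equiv), THF, −78 °C; MeI (1.2 equiv), −78 → −30 °C; then H2O
Reagents that add atoms: iodomethane, CI
Why: α′-Alkylation of the alkoxide–enolate dianion (kinetic cross-conjugated enolate) puts the C14 methyl on C10; the new centre is not controlled because it becomes planar in step 3.

Step 3
Reactants: 4 (4R)-4-hydroxy-6-methylcyclohex-2-en-1-one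
Product: 5 (1R,5R)-5-hydroxy-1-methyl-2-oxocyclohex-3-en-1-yl acetate
Conditions: Mn(OAc)3·2H2O (2.5 equiv), PhH, reflux (Dean–Stark)
Reagents that add atoms: manganese triacetate, CC(=O)[O-].CC(=O)[O-].CC(=O)[O-].[Mn+3]
Why: α′-Acetoxylation of an enone by trivalent manganese (manganese enolate, α-keto radical, acetate transfer); both epimers of 4 converge, and acetate is delivered axially, anti to the pseudo-equatorial C8 oxygen, so C10 is set R with OAc trans to OH.

Step 4
Reactants: 5 (1R,5R)-5-hydroxy-1-methyl-2-oxocyclohex-3-en-1-yl acetate; 6 ethynyltrimethylsilane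
Product: 7 (1R,4R,5R)-5-hydroxy-1-methyl-2-oxo-4-[(trimethylsilyl)ethynyl]cyclohexyl acetate
Conditions: 6 (3 equiv), n-BuLi, Et2O, 0 °C; Me2AlCl, 0 °C → rt; then 5, toluene–Et2O, 0 °C → rt; cold 1 M HCl
Reagents that add atoms: none
Why: Hydroxyl-directed conjugate alkynylation (the alkynylalane, bound as the aluminium alkoxide of C8–OH, delivers the alkynyl group to the same face of the s-trans enone) sets C7 as R with the C11≡C13 unit cis to the C8 oxygen.

Step 5
Reactants: 7 (1R,4R,5R)-5-hydroxy-1-methyl-2-oxo-4-[(trimethylsilyl)ethynyl]cyclohexyl acetate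
Product: 8 (1R,4R,5R)-1-methyl-2-oxo-5-[(triethylsilyl)oxy]-4-[(trimethylsilyl)ethynyl]cyclohexyl acetate
Conditions: TESCl, imidazole, CH2Cl2, 0 °C
Reagents that add atoms: chlorotriethylsilane, CC[Si](Cl)(CC)CC
Why: Silyl ether formation on the only free hydroxyl keeps the C8 oxygen blocked until the lactone has been closed on C6.

Step 6
Reactants: 8 (1R,4R,5R)-1-methyl-2-oxo-5-[(triethylsilyl)oxy]-4-[(trimethylsilyl)ethynyl]cyclohexyl acetate; 9 but-3-en-2-one
Product: 11 (1R,3R,4R,4aR)-1-methyl-7-oxo-3-[(triethylsilyl)oxy]-4-[(trimethylsilyl)ethynyl]-1,2,3,4,4a,5,6,7-octahydronaphthalen-1-yl acetate, via diketone 10 (not isolated)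
Conditions: 9 (1.5 equiv), KOt-Bu (0.1 equiv), t-BuOH–THF, 0 °C; then pyrrolidine (0.5 equiv), AcOH (0.5 equiv), toluene, 60 °C
Reagents that add atoms: none
Why: Robinson annulation (Michael addition at C6, the only enolisable α-carbon, then amine/acid-promoted aldol condensation) builds ring A; C6 equilibrates to the epimer with C5 equatorial and cis to the axial alkynyl group, because the alternative suffers 1,3-diaxial OAc/C5 or Me/OTES contacts.

Step 7
Reactants: 11 (1R,3R,4R,4aR)-1-methyl-7-oxo-3-[(triethylsilyl)oxy]-4-[(trimethylsilyl)ethynyl]-1,2,3,4,4a,5,6,7-octahydronaphthalen-1-yl acetate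
Product: 12 (1R,3R,4R,4aR,6S)-1,6-dimethyl-7-oxo-3-[(triethylsilyl)oxy]-4-[(trimethylsilyl)ethynyl]-1,2,3,4,4a,5,6,7-octahydronaphthalen-1-yl acetate
Conditions: LiHMDS (1.05 equiv), THF, −78 °C; MeI (3 equiv), −78 → −40 °C
Reagents that add atoms: iodomethane, CI
Why: Kinetic α′-enolate alkylation of the enone; axial attack on the face carrying H6 (the usual trans-4,6 outcome for 4-substituted cyclohexenone enolates) sets C4 as S.

Step 8
Reactants: 12 (1R,3R,4R,4aR,6S)-1,6-dimethyl-7-oxo-3-[(triethylsilyl)oxy]-4-[(trimethylsilyl)ethynyl]-1,2,3,4,4a,5,6,7-octahydronaphthalen-1-yl acetate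
Product: 13 (1R,3R,4R,4aR,6S,7R)-7-hydroxy-1,6-dimethyl-3-[(triethylsilyl)oxy]-4-[(trimethylsilyl)ethynyl]-1,2,3,4,4a,5,6,7-octahydronaphthalen-1-yl acetate
Conditions: 2-methyl-CBS-oxazaborolidine (0.5 equiv, enantiomer chosen for the C3 configuration of 13), catecholborane (2 equiv), toluene, −78 °C; aq. NaHCO3 work-up
Reagents that add atoms: none
Why: Corey–Bakshi–Shibata reduction under catalyst control (alkenyl side as the large group) delivers hydride to the face syn to the C4 methyl, giving the C3 carbinol trans to that methyl.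

Step 9
Reactants: 13 (1R,3R,4R,4aR,6S,7R)-7-hydroxy-1,6-dimethyl-3-[(triethylsilyl)oxy]-4-[(trimethylsilyl)ethynyl]-1,2,3,4,4a,5,6,7-octahydronaphthalen-1-yl acetate
Product: 14 (1R,3R,4R,4aR,6S,7R)-7-[(tert-butyldimethylsilyl)oxy]-1,6-dimethyl-3-[(triethylsilyl)oxy]-4-[(trimethylsilyl)ethynyl]-1,2,3,4,4a,5,6,7-octahydronaphthalen-1-yl acetate
Conditions: TBSOTf, 2,6-lutidine, CH2Cl2, −78 °C
Reagents that add atoms: tert-butyldimethylsilyl triflate, CC(C)(C)[Si](C)(C)OS(=O)(=O)C(F)(F)F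
Why: Silyl ether formation gives C3 a protecting group that outlasts the TES ether on C8, so the two oxygens can be told apart at the end.

Step 10
Reactants: 14 (1R,3R,4R,4aR,6S,7R)-7-[(tert-butyldimethylsilyl)oxy]-1,6-dimethyl-3-[(triethylsilyl)oxy]-4-[(trimethylsilyl)ethynyl]-1,2,3,4,4a,5,6,7-octahydronaphthalen-1-yl acetate
Product: 15 (1R,3R,4R,4aR,6S,7S)-7-[(tert-butyldimethylsilyl)oxy]-1,6-dimethyl-3-[(triethylsilyl)oxy]-8a-[(triethylsilyl)peroxy]-4-[(trimethylsilyl)ethynyl]decahydronaphthalen-1-yl acetate (both C8a epimers)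
Conditions: Co(C11H19O2)2 [cobalt bis(2,2,6,6-tetramethylheptane-3,5-dionate), 10 mol%], O2 (1 atm), Et3SiH (2.5 equiv), 1,2-dichloroethane, rt
Reagents that add atoms: oxygen, O=O; triethylsilane, CC[SiH](CC)CC
Why: Mukaiyama–Isayama hydroperoxysilylation (hydrogen-atom transfer to C2, trapping of the tertiary C1 radical by O2) puts the peroxide on the ring-fusion carbon; both C1 epimers serve because C1 becomes the ketone.

Step 11
Reactants: 15 (1R,3R,4R,4aR,6S,7S)-7-[(tert-butyldimethylsilyl)oxy]-1,6-dimethyl-3-[(triethylsilyl)oxy]-8a-[(triethylsilyl)peroxy]-4-[(trimethylsilyl)ethynyl]decahydronaphthalen-1-yl acetate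
Product: 18 (1R,4S,5S,7R,8S,9R)-4-[(tert-butyldimethylsilyl)oxy]-8-ethynyl-7-hydroxy-1,5-dimethyl-2-oxo-9-[(triethylsilyl)oxy]cyclodecyl acetate, via oxocarbenium triflate 16 (not isolated), via silylalkynyl hydroxy ketone 17 (not isolated)
Conditions: TMSOTf (1.2 equiv), 2,6-di-tert-butyl-4-methylpyridine (1.5 equiv), CH2Cl2, −78 → −40 °C; then H2O–THF, NaHCO3, 0 °C; then K2CO3 (0.2 equiv), MeOH, 0 °C
Reagents that add atoms: water, O
Why: Proposed new method: a silyl-triflate-triggered Criegee rearrangement of a tertiary trialkylsilyl peroxide – Me3Si+ adds to the distal peroxide oxygen to make a neutral disiloxane leaving group, and O–O heterolysis is concerted with 1,2-shift of the antiperiplanar ring-fusion carbon C6 from C1 to oxygen (C6, a secondary alkyl group, should outrun the primary C2 and the fully substituted C10, which is inductively deactivated by its acetoxy group); the shift goes with retention at C6 and opens the 6/6 bicycle to the ten-membered ring as a bridged oxocarbenium ion, which water converts to the 6-hydroxy ketone before K2CO3/MeOH frees the alkyne; the closest known reaction types are the Criegee rearrangement of 9-decalyl peresters to 6-hydroxycyclodecanone and the acid-promoted Hock cleavage of hydroperoxides.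

Step 12
Reactants: 18 (1R,4S,5S,7R,8S,9R)-4-[(tert-butyldimethylsilyl)oxy]-8-ethynyl-7-hydroxy-1,5-dimethyl-2-oxo-9-[(triethylsilyl)oxy]cyclodecyl acetate
Product: 19 (3S,4S,6R,7S,8R,10R)-10-acetoxy-3-[(tert-butyldimethylsilyl)oxy]-1-oxo-8-[(triethylsilyl)oxy]germacr-11(13)-en-12,6-olide
Conditions: PdCl2 (5 mol%), SnCl2 (5 mol%), PPh3 (10 mol%), CO (8 atm), MeCN, 75 °C
Reagents that add atoms: carbon monoxide, [C-]#[O+]
Why: Norton-type palladium-catalysed cyclocarbonylation of a homopropargylic alcohol (the alkoxycarbonyl-palladium species from C6–OH adds syn across the alkyne, then protonolysis) forms the α-methylene-γ-lactone on the only free hydroxyl, so the trans ring fusion follows from the existing C6 and C7 centres.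

Step 13
Reactants: 19 (3S,4S,6R,7S,8R,10R)-10-acetoxy-3-[(tert-butyldimethylsilyl)oxy]-1-oxo-8-[(triethylsilyl)oxy]germacr-11(13)-en-12,6-olide
Product: 20 (3S,4S,6R,7R,8R,10R)-10-acetoxy-3-[(tert-butyldimethylsilyl)oxy]-8-hydroxy-1-oxogermacr-11(13)-en-12,6-olide
Conditions: PPTS (0.2 equiv), MeOH–CH2Cl2, 0 °C
Reagents that add atoms: none
Why: Acid-catalysed methanolysis cleaves the secondary TES ether much faster than the TBS ether, freeing C8–OH alone (the C7 descriptor changes only through priorities).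

Step 14
Reactants: 20 (3S,4S,6R,7R,8R,10R)-10-acetoxy-3-[(tert-butyldimethylsilyl)oxy]-8-hydroxy-1-oxogermacr-11(13)-en-12,6-olide; 21 angelic acid
Product: 22 (3S,4S,6R,7S,8R,10R)-10-acetoxy-8-angeloyloxy-3-[(tert-butyldimethylsilyl)oxy]-1-oxogermacr-11(13)-en-12,6-olide
Conditions: 21 (3 equiv), 2,4,6-trichlorobenzoyl chloride, Et3N, toluene, rt; then 20, toluene, 80 °C
Reagents that add atoms: none
Why: Yamaguchi-type mixed-anhydride esterification, run without DMAP to keep the Z double bond, acylates C8–OH with retention at C8.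

Step 15
Reactants: 22 (3S,4S,6R,7S,8R,10R)-10-acetoxy-8-angeloyloxy-3-[(tert-butyldimethylsilyl)oxy]-1-oxogermacr-11(13)-en-12,6-olide
Product: 23 (3S,4S,6R,7S,8R,10R)-10-acetoxy-8-angeloyloxy-3-hydroxy-1-oxogermacr-11(13)-en-12,6-olide (CNP0141210.1)
Conditions: HF·pyridine, pyridine, THF, 0 °C → rt
Reagents that add atoms: none
Why: Fluoride-mediated desilylation frees C3–OH under mildly acidic conditions that leave the acetate, angelate, α-methylene lactone and β-hydroxy ketone intact.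

## Compound list

1 | cyclohexa-1,3-diene | C1=CC=CCC1 | starting material
2 | 2,3-dioxabicyclo[2.2.2]oct-5-ene (meso endoperoxide) | C1CC2C=CC1OO2 | intermediate
3 | (R)-4-hydroxycyclohex-2-en-1-one | O=C1C=C[C@H](O)CC1 | intermediate
4 | (4R)-4-hydroxy-6-methylcyclohex-2-en-1-one (both C6 epimers) | O=C1C=C[C@H](O)CC1C | intermediate
5 | (1R,5R)-5-hydroxy-1-methyl-2-oxocyclohex-3-en-1-yl acetate | O=C1C=C[C@H](O)C[C@@]1(C)OC(C)=O | intermediate
6 | ethynyltrimethylsilane | C#C[Si](C)(C)C | starting material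
7 | (1R,4R,5R)-5-hydroxy-1-methyl-2-oxo-4-[(trimethylsilyl)ethynyl]cyclohexyl acetate | O=C1C[C@H](C#C[Si](C)(C)C)[C@H](O)C[C@@]1(C)OC(C)=O | intermediate
8 | (1R,4R,5R)-1-methyl-2-oxo-5-[(triethylsilyl)oxy]-4-[(trimethylsilyl)ethynyl]cyclohexyl acetate | O=C1C[C@H](C#C[Si](C)(C)C)[C@H](O[Si](CC)(CC)CC)C[C@@]1(C)OC(C)=O | intermediate
9 | but-3-en-2-one (methyl vinyl ketone) | C=CC(C)=O | starting material
10 | (1R,3R,4R,5R)-1-methyl-2-oxo-3-(3-oxobutyl)-5-[(triethylsilyl)oxy]-4-[(trimethylsilyl)ethynyl]cyclohexyl acetate | CC(=O)CC[C@@H]1[C@H](C#C[Si](C)(C)C)[C@H](O[Si](CC)(CC)CC)C[C@@](C)(OC(C)=O)C1=O | intermediate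
11 | (1R,3R,4R,4aR)-1-methyl-7-oxo-3-[(triethylsilyl)oxy]-4-[(trimethylsilyl)ethynyl]-1,2,3,4,4a,5,6,7-octahydronaphthalen-1-yl acetate | O=C1CC[C@@H]2[C@H](C#C[Si](C)(C)C)[C@H](O[Si](CC)(CC)CC)C[C@@](C)(OC(C)=O)C2=C1 | intermediate
12 | (1R,3R,4R,4aR,6S)-1,6-dimethyl-7-oxo-3-[(triethylsilyl)oxy]-4-[(trimethylsilyl)ethynyl]-1,2,3,4,4a,5,6,7-octahydronaphthalen-1-yl acetate | O=C1[C@@H](C)C[C@@H]2[C@H](C#C[Si](C)(C)C)[C@H](O[Si](CC)(CC)CC)C[C@@](C)(OC(C)=O)C2=C1 | intermediate
13 | (1R,3R,4R,4aR,6S,7R)-7-hydroxy-1,6-dimethyl-3-[(triethylsilyl)oxy]-4-[(trimethylsilyl)ethynyl]-1,2,3,4,4a,5,6,7-octahydronaphthalen-1-yl acetate | O[C@@H]1[C@@H](C)C[C@@H]2[C@H](C#C[Si](C)(C)C)[C@H](O[Si](CC)(CC)CC)C[C@@](C)(OC(C)=O)C2=C1 | intermediate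
14 | (1R,3R,4R,4aR,6S,7R)-7-[(tert-butyldimethylsilyl)oxy]-1,6-dimethyl-3-[(triethylsilyl)oxy]-4-[(trimethylsilyl)ethynyl]-1,2,3,4,4a,5,6,7-octahydronaphthalen-1-yl acetate | CC(C)(C)[Si](C)(C)O[C@@H]1[C@@H](C)C[C@@H]2[C@H](C#C[Si](C)(C)C)[C@H](O[Si](CC)(CC)CC)C[C@@](C)(OC(C)=O)C2=C1 | intermediate
15 | (1R,3R,4R,4aR,6S,7S)-7-[(tert-butyldimethylsilyl)oxy]-1,6-dimethyl-3-[(triethylsilyl)oxy]-8a-[(triethylsilyl)peroxy]-4-[(trimethylsilyl)ethynyl]decahydronaphthalen-1-yl acetate (both C8a epimers) | CC(C)(C)[Si](C)(C)O[C@@H]1[C@@H](C)C[C@@H]2[C@H](C#C[Si](C)(C)C)[C@H](O[Si](CC)(CC)CC)C[C@@](C)(OC(C)=O)C2(OO[Si](CC)(CC)CC)C1 | intermediate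
16 | C1=O(+)–C6 bridged oxocarbenium triflate of the ten-membered ring (11-oxoniabicyclo[4.4.1]undecene core; substituents as in 17) | [C@H]12C[C@H](C)[C@@H](O[Si](C)(C)C(C)(C)C)CC(=[O+]1)[C@](C)(OC(C)=O)C[C@@H](O[Si](CC)(CC)CC)[C@H]2C#C[Si](C)(C)C.[O-]S(=O)(=O)C(F)(F)F | intermediate
17 | (1R,4S,5S,7R,8S,9R)-4-[(tert-butyldimethylsilyl)oxy]-7-hydroxy-1,5-dimethyl-2-oxo-9-[(triethylsilyl)oxy]-8-[(trimethylsilyl)ethynyl]cyclodecyl acetate | O[C@@H]1C[C@H](C)[C@@H](O[Si](C)(C)C(C)(C)C)CC(=O)[C@](C)(OC(C)=O)C[C@@H](O[Si](CC)(CC)CC)[C@H]1C#C[Si](C)(C)C | intermediate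
18 | (1R,4S,5S,7R,8S,9R)-4-[(tert-butyldimethylsilyl)oxy]-8-ethynyl-7-hydroxy-1,5-dimethyl-2-oxo-9-[(triethylsilyl)oxy]cyclodecyl acetate | O[C@@H]1C[C@H](C)[C@@H](O[Si](C)(C)C(C)(C)C)CC(=O)[C@](C)(OC(C)=O)C[C@@H](O[Si](CC)(CC)CC)[C@H]1C#C | intermediate
19 | (3S,4S,6R,7S,8R,10R)-10-acetoxy-3-[(tert-butyldimethylsilyl)oxy]-1-oxo-8-[(triethylsilyl)oxy]germacr-11(13)-en-12,6-olide | C=C1C(=O)O[C@@H]2C[C@H](C)[C@@H](O[Si](C)(C)C(C)(C)C)CC(=O)[C@](C)(OC(C)=O)C[C@@H](O[Si](CC)(CC)CC)[C@@H]12 | intermediate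
20 | (3S,4S,6R,7R,8R,10R)-10-acetoxy-3-[(tert-butyldimethylsilyl)oxy]-8-hydroxy-1-oxogermacr-11(13)-en-12,6-olide | C=C1C(=O)O[C@@H]2C[C@H](C)[C@@H](O[Si](C)(C)C(C)(C)C)CC(=O)[C@](C)(OC(C)=O)C[C@@H](O)[C@@H]12 | intermediate
21 | angelic acid, (Z)-2-methylbut-2-enoic acid | C/C=C(/C)C(=O)O | starting material
22 | (3S,4S,6R,7S,8R,10R)-10-acetoxy-8-angeloyloxy-3-[(tert-butyldimethylsilyl)oxy]-1-oxogermacr-11(13)-en-12,6-olide | C=C1C(=O)O[C@@H]2C[C@H](C)[C@@H](O[Si](C)(C)C(C)(C)C)CC(=O)[C@](C)(OC(C)=O)C[C@@H](OC(=O)/C(C)=C\C)[C@@H]12 | intermediate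
23 | (3S,4S,6R,7S,8R,10R)-10-acetoxy-8-angeloyloxy-3-hydroxy-1-oxogermacr-11(13)-en-12,6-olide (CNP0141210.1) | C=C1C(=O)O[C@@H]2C[C@H](C)[C@@H](O)CC(=O)[C@](C)(OC(C)=O)C[C@@H](OC(=O)/C(C)=C\C)[C@@H]12 | target

## Step count and risks

Total steps: 15. Longest linear sequence: 15 (the route is linear from 1; 6, 9 and 21 are added as purchased reagents).

Step 11 (the proposed new step) is the most likely to fail. The acetoxylated C10 could migrate instead of C6, or the C10 acetate could take part in ionisation at C1. Fallback with known chemistry, the classical two-stage perester route: starting from 15, K2CO3 in MeOH at 0 °C cleaves the peroxide O–Si bond and the alkynyl silyl group to give the free tertiary hydroperoxide F1. 4-Nitrobenzoyl chloride and pyridine in CH2Cl2 at 0 °C give the 4-nitroperbenzoate F2. On warming in CH2Cl2–MeNO2 this undergoes the classical Criegee rearrangement to the C1–O–C6 bridged ketal 4-nitrobenzoate F3. Brief hydrolysis of this acylal with aqueous K2CO3 in MeOH returns the route at 18.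

Step 3 is the second risk. The free γ-hydroxy enone may dehydrate to a phenol in hot benzene, and a tertiary α′-C–H is being oxidised with only modest facial bias. Fallback, moving the oxidation to the protected enone: starting from 4, TESCl and imidazole give (4R)-6-methyl-4-[(triethylsilyl)oxy]cyclohex-2-en-1-one F4. Mn(OAc)3 in refluxing benzene, now on a substrate that cannot dehydrate and whose bulky silyloxy group enforces anti attack, gives (1R,5R)-1-methyl-2-oxo-5-[(triethylsilyl)oxy]cyclohex-3-en-1-yl acetate F5. HF·pyridine removes the silyl group and returns the route at 5.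

Step 8 is the third risk. The catalyst must deliver hydride syn to the axial C4 methyl, against the substrate's own preference. Fallback, substrate control followed by inversion: starting from 12, NaBH4 with CeCl3·7H2O in MeOH at −78 °C (Luche reduction, hydride anti to the methyl) gives the C3-epimeric allylic alcohol F6. A Mitsunobu reaction with chloroacetic acid, PPh3 and DIAD (nucleophile enters on the unhindered face) gives the inverted chloroacetate F7. Thiourea and NaHCO3 in EtOH cleave the chloroacetate and return the route at 13.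

Further compounds
F1 | step 11 | (1R,3R,4R,4aR,6S,7S)-7-[(tert-butyldimethylsilyl)oxy]-4-ethynyl-8a-hydroperoxy-1,6-dimethyl-3-[(triethylsilyl)oxy]decahydronaphthalen-1-yl acetate (both C8a epimers) | CC(C)(C)[Si](C)(C)O[C@@H]1[C@@H](C)C[C@@H]2[C@H](C#C)[C@H](O[Si](CC)(CC)CC)C[C@@](C)(OC(C)=O)C2(OO)C1
F2 | step 11 | 4-nitroperbenzoate (O–O acylated) of F1 | CC(C)(C)[Si](C)(C)O[C@@H]1[C@@H](C)C[C@@H]2[C@H](C#C)[C@H](O[Si](CC)(CC)CC)C[C@@](C)(OC(C)=O)C2(OOC(=O)c3ccc(cc3)[N+](=O)[O-])C1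
F3 | step 11 | C1–O–C6 bridged ketal 1-(4-nitrobenzoate) corresponding to 18 (11-oxabicyclo[4.4.1]undecane core) | [C@H]12C[C@H](C)[C@@H](O[Si](C)(C)C(C)(C)C)CC(O1)(OC(=O)c3ccc(cc3)[N+](=O)[O-])[C@](C)(OC(C)=O)C[C@@H](O[Si](CC)(CC)CC)[C@H]2C#C
F4 | step 3 | (4R)-6-methyl-4-[(triethylsilyl)oxy]cyclohex-2-en-1-one (both C6 epimers) | O=C1C=C[C@H](O[Si](CC)(CC)CC)CC1C
F5 | step 3 | (1R,5R)-1-methyl-2-oxo-5-[(triethylsilyl)oxy]cyclohex-3-en-1-yl acetate | O=C1C=C[C@H](O[Si](CC)(CC)CC)C[C@@]1(C)OC(C)=O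
F6 | step 8 | (1R,3R,4R,4aR,6S,7S)-7-hydroxy-1,6-dimethyl-3-[(triethylsilyl)oxy]-4-[(trimethylsilyl)ethynyl]-1,2,3,4,4a,5,6,7-octahydronaphthalen-1-yl acetate (C3 epimer of 13) | O[C@H]1[C@@H](C)C[C@@H]2[C@H](C#C[Si](C)(C)C)[C@H](O[Si](CC)(CC)CC)C[C@@](C)(OC(C)=O)C2=C1
F7 | step 8 | (1R,3R,4R,4aR,6S,7R)-7-(chloroacetoxy)-1,6-dimethyl-3-[(triethylsilyl)oxy]-4-[(trimethylsilyl)ethynyl]-1,2,3,4,4a,5,6,7-octahydronaphthalen-1-yl acetate | ClCC(=O)O[C@@H]1[C@@H](C)C[C@@H]2[C@H](C#C[Si](C)(C)C)[C@H](O[Si](CC)(CC)CC)C[C@@](C)(OC(C)=O)C2=C1
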